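The biflavone is cut at the bond between C3 of pyranone ring C of the acacetin unit and C6'' of ring A of the apigenin unit, so that both halves come from catalogue flavones. The key step exploits C3–H, the only hydrogen on ring C, which sits beside the C4 carbonyl: carbonyl-directed zincation with TMPZnCl·LiCl turns benzyl-protected acacetin itself into the nucleophile, and a Negishi coupling in the same flask joins it to 6''-iodoapigenin tribenzyl ether. The iodine is placed at C6'' beforehand because the chelated 5''-OH of ring A steers iodination to its ortho carbon. One hydrogenolysis then frees all five phenols and leaves the 4'-methyl ether.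

Key step: step 5

Remark on the chemistry: the target is drawn without stereodescriptors, so the C3–C6'' axis (four ortho substituents) is treated as configurationally unassigned and is made without stereocontrol; acacetin and apigenin are taken as commercial starting materials.
Locants: unprimed and single-primed for the acacetin unit, double- and triple-primed for the apigenin unit.

Step 1
Reactants: 1 acacetin (5,7-dihydroxy-2-(4-methoxyphenyl)-4H-chromen-4-one)
Product: 2 5,7-bis(benzyloxy)-2-(4-methoxyphenyl)-4H-chromen-4-one (acacetin dibenzyl ether)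
Conditions: BnBr (3 equiv), K2CO3, Bu4NI (cat.), DMF, 80 °C
Reagents that add atoms: benzyl bromide, BrCc1ccccc1
Why: Williamson O-alkylation under forcing conditions should benzylate both the free 7-OH and the carbonyl-chelated 5-OH, so that no acidic proton is left for the zinc amide base of step 5.

Step 2
Reactants: 3 apigenin (5,7-dihydroxy-2-(4-hydroxyphenyl)-4H-chromen-4-one)
Product: 4 7-(benzyloxy)-2-[4-(benzyloxy)phenyl]-5-hydroxy-4H-chromen-4-one
Conditions: BnBr (2.1 equiv), K2CO3, acetone, reflux
Reagents that add atoms: benzyl bromide, BrCc1ccccc1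
Why: Williamson O-alkylation under mild conditions should take the 7''-OH and 4'''-OH only, because the 5''-OH is hydrogen-bonded to the C4'' carbonyl, is the least nucleophilic, and stays free to direct the iodination.

Step 3
Reactants: 4 7-(benzyloxy)-2-[4-(benzyloxy)phenyl]-5-hydroxy-4H-chromen-4-one
Product: 5 7-(benzyloxy)-2-[4-(benzyloxy)phenyl]-5-hydroxy-6-iodo-4H-chromen-4-one
Conditions: BnMe3N+ ICl2− (1.05 equiv), CaCO3, CH2Cl2–MeOH, 25 °C
Reagents that add atoms: benzyltrimethylammonium dichloroiodate, C[N+](C)(C)Cc1ccccc1.Cl[I-]Cl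
Why: Electrophilic aromatic iodination of a 5-hydroxy-7-alkoxyflavone is steered by the free chelated 5-OH to its ortho carbon C6 of ring A (5-O-alkyl ethers react at C8 instead), and one equivalent of this mild reagent with CaCO3 as acid scavenger should leave ring B and the benzyl ethers untouched.

Step 4
Reactants: 5 7-(benzyloxy)-2-[4-(benzyloxy)phenyl]-5-hydroxy-6-iodo-4H-chromen-4-one
Product: 6 5,7-bis(benzyloxy)-2-[4-(benzyloxy)phenyl]-6-iodo-4H-chromen-4-one (6''-iodoapigenin tribenzyl ether)
Conditions: BnBr (1.5 equiv), K2CO3, DMF, 70 °C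
Reagents that add atoms: benzyl bromide, BrCc1ccccc1
Why: Williamson O-alkylation of the chelated phenol in DMF removes the only acidic proton of the electrophile, so that it cannot quench the organozinc partner in step 5.

Step 5
Reactants: 2 acacetin dibenzyl ether; 6 6''-iodoapigenin tribenzyl ether
Product: 8 5,7-bis(benzyloxy)-3-{5,7-bis(benzyloxy)-2-[4-(benzyloxy)phenyl]-4-oxo-4H-chromen-6-yl}-2-(4-methoxyphenyl)-4H-chromen-4-one (pentabenzyl ether of the target), via chlorozinc flavone 7 (not isolated)
Conditions: 2 (1.3 equiv), TMPZnCl·LiCl (1.2 equiv), THF, 25 °C; then 6 (1.0 equiv), Pd2(dba)3 (2.5 mol%), RuPhos (10 mol%), THF–NMP, 65 °C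
Reagents that add atoms: none
Why: Directed deprotonative zincation followed by Negishi cross-coupling: the hindered zinc amide, held by the C4 carbonyl oxygen, removes C3–H, the only hydrogen on ring C, and gives the covalent alkenylzinc 7, which at 25 °C should neither open the pyranone ring by beta-elimination of O1 nor add to carbonyl groups. Zerovalent palladium then inserts into the C6''–I bond of 6, the alkenyl group passes from zinc to palladium, and reductive elimination forms the C3–C6'' bond. The closest known reaction type is the zincation of chromones with TMP–zinc bases and Negishi arylation at C3 (the isoflavone pattern), applied here to a 2-aryl chromone and a di-ortho-alkoxy aryl iodide, with a bulky dialkylbiarylphosphine ligand of the kind established for tri- and tetra-ortho-substituted biaryl Negishi couplings. No ring is closed and no stereocentre is set; the new axis forms without stereocontrol. The step needs site selectivity in the metalation and chemoselectivity in the coupling: the ring A and ring B hydrogens and the benzylic OCH2 groups are too weakly acidic for a zinc amide at 25 °C, the base is kept below the amount of 2 so that none is left to metalate C3''–H of 6 or of 8, and 6 carries a single carbon–halogen bond.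

Step 6
Reactants: 8 pentabenzyl ether of the target
Product: 9 3-[5,7-dihydroxy-2-(4-hydroxyphenyl)-4-oxo-4H-chromen-6-yl]-5,7-dihydroxy-2-(4-methoxyphenyl)-4H-chromen-4-one (CNP0273516.0)
Conditions: H2 (1 atm), Pd/C (10 wt% palladium on carbon), THF–MeOH, 25 °C
Reagents that add atoms: none
Why: Catalytic hydrogenolysis should cleave the five benzyl aryl ethers in one operation, while the aryl methyl ether is inert and the conjugated, aryl-substituted C2=C3 and C2''=C3'' bonds of the pyranone rings are not expected to be reduced at 1 atm and room temperature.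

Compound list
1 | acacetin, 5,7-dihydroxy-2-(4-methoxyphenyl)-4H-chromen-4-one | COc1ccc(-c2cc(=O)c3c(O)cc(O)cc3o2)cc1 | starting material
2 | 5,7-bis(benzyloxy)-2-(4-methoxyphenyl)-4H-chromen-4-one | COc1ccc(-c2cc(=O)c3c(OCc4ccccc4)cc(OCc4ccccc4)cc3o2)cc1 | intermediate
3 | apigenin, 5,7-dihydroxy-2-(4-hydroxyphenyl)-4H-chromen-4-one | O=c1cc(-c2ccc(O)cc2)oc2cc(O)cc(O)c12 | starting material
4 | 7-(benzyloxy)-2-[4-(benzyloxy)phenyl]-5-hydroxy-4H-chromen-4-one | O=c1cc(-c2ccc(OCc3ccccc3)cc2)oc2cc(OCc3ccccc3)cc(O)c12 | intermediate
5 | 7-(benzyloxy)-2-[4-(benzyloxy)phenyl]-5-hydroxy-6-iodo-4H-chromen-4-one | O=c1cc(-c2ccc(OCc3ccccc3)cc2)oc2cc(OCc3ccccc3)c(I)c(O)c12 | intermediate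
6 | 5,7-bis(benzyloxy)-2-[4-(benzyloxy)phenyl]-6-iodo-4H-chromen-4-one | O=c1cc(-c2ccc(OCc3ccccc3)cc2)oc2cc(OCc3ccccc3)c(I)c(OCc3ccccc3)c12 | intermediate
7 | chloro[5,7-bis(benzyloxy)-2-(4-methoxyphenyl)-4-oxo-4H-chromen-3-yl]zinc, formed as its LiCl complex, not isolated | COc1ccc(-c2oc3cc(OCc4ccccc4)cc(OCc4ccccc4)c3c(=O)c2[Zn]Cl)cc1 | intermediate
8 | 5,7-bis(benzyloxy)-3-{5,7-bis(benzyloxy)-2-[4-(benzyloxy)phenyl]-4-oxo-4H-chromen-6-yl}-2-(4-methoxyphenyl)-4H-chromen-4-one | COc1ccc(-c2oc3cc(OCc4ccccc4)cc(OCc4ccccc4)c3c(=O)c2-c2c(OCc3ccccc3)cc3oc(-c4ccc(OCc5ccccc5)cc4)cc(=O)c3c2OCc2ccccc2)cc1 | intermediate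
9 | 3-[5,7-dihydroxy-2-(4-hydroxyphenyl)-4-oxo-4H-chromen-6-yl]-5,7-dihydroxy-2-(4-methoxyphenyl)-4H-chromen-4-one (CNP0273516.0) | COc1ccc(-c2oc3cc(O)cc(O)c3c(=O)c2-c2c(O)cc3oc(-c4ccc(O)cc4)cc(=O)c3c2O)cc1 | target

Total step count: 6 (convergent; step 1 on the acacetin branch, steps 2 to 4 on the apigenin branch, steps 5 and 6 after the union).
Longest linear sequence: 5 steps (3 to 4 to 5 to 6 to 8 to 9, that is steps 2, 3, 4, 5 and 6).

Steps most likely to fail

Step 5. The metalation of 2 may be incomplete or go to the wrong site. Alternatively, transmetalation and reductive elimination at the fourfold ortho-substituted axis may be so slow that the organozinc is protonated and the iodide reduced instead of coupled. The fallback reverses the polarity and changes the metal. It sets out from 2 and 6. Compound 2 is lithiated at C3 with LiN(iPr)2 in THF at −78 °C to the 3-lithio derivative of 2 F1, which is quenched with I2 to give 5,7-bis(benzyloxy)-3-iodo-2-(4-methoxyphenyl)-4H-chromen-4-one F2. Compound 6 is borylated with pinacolborane (PdCl2(MeCN)2, SPhos, Et3N, dioxane, 80 °C), conditions suited to di-ortho-substituted aryl iodides, to give the 6-pinacolboronate of apigenin tribenzyl ether F3. Suzuki–Miyaura coupling of F2 with F3 (Pd(OAc)2, SPhos, K3PO4, toluene–water, 100 °C) comes back to the route at 8.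

Step 3. Regiocontrol may be lost in the iodination, with attack at C8'' or double iodination at C6'' and C8''. The fallback replaces substitution on the neutral phenol by iodination of a preformed metal phenoxide. It sets out from 4, which with TlOAc in CH2Cl2 at 25 °C should form the thallium 5-phenoxide of 4 (ArOTl, monovalent thallium) F4. Addition of I2 then delivers iodine from the metal-bound oxygen to the ortho carbon C6'', and the fallback comes back to the route at 5.

Step 4. O-alkylation of the 5''-OH may stay incomplete, because this phenol is chelated to the carbonyl and flanked by the iodine. The fallback drops this protecting group. It sets out from 5, which is coupled as the free phenol with the zinc reagent 7 (1.5 equiv, added slowly; Pd(OAc)2, SPhos, THF, 25 to 40 °C). Organozinc cross-coupling is known to tolerate free phenols when transmetalation outpaces proton transfer. This should give the tetrabenzyl ether of the target with free 5''-OH F5. Hydrogenolysis of F5 under the conditions of step 6 comes back to the route at 9.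

Further compounds
F1 | step 5 | 3-lithio derivative of 2, [5,7-bis(benzyloxy)-2-(4-methoxyphenyl)-4-oxo-4H-chromen-3-yl]lithium | COc1ccc(-c2oc3cc(OCc4ccccc4)cc(OCc4ccccc4)c3c(=O)c2[Li])cc1
F2 | step 5 | 5,7-bis(benzyloxy)-3-iodo-2-(4-methoxyphenyl)-4H-chromen-4-one | COc1ccc(-c2oc3cc(OCc4ccccc4)cc(OCc4ccccc4)c3c(=O)c2I)cc1
F3 | step 5 | 5,7-bis(benzyloxy)-2-[4-(benzyloxy)phenyl]-6-(4,4,5,5-tetramethyl-1,3,2-dioxaborolan-2-yl)-4H-chromen-4-one | O=c1cc(-c2ccc(OCc3ccccc3)cc2)oc2cc(OCc3ccccc3)c(B3OC(C)(C)C(C)(C)O3)c(OCc3ccccc3)c12
F4 | step 3 | thallium 5-phenoxide of 4 (ArOTl) | O=c1cc(-c2ccc(OCc3ccccc3)cc2)oc2cc(OCc3ccccc3)cc([O-])c12.[Tl+]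
F5 | step 4 | 5,7-bis(benzyloxy)-3-{7-(benzyloxy)-2-[4-(benzyloxy)phenyl]-5-hydroxy-4-oxo-4H-chromen-6-yl}-2-(4-methoxyphenyl)-4H-chromen-4-one | COc1ccc(-c2oc3cc(OCc4ccccc4)cc(OCc4ccccc4)c3c(=O)c2-c2c(OCc3ccccc3)cc3oc(-c4ccc(OCc5ccccc5)cc4)cc(=O)c3c2O)cc1
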